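The route rests on cutting the allyl–alkyl bond C8–C9 (dec-6-enoate numbering, C1 = ester carbon). C8 is the CH2 on C7 that lies cis to C5 across the 6Z-configured C6=C7 alkene; C9 is the CH2 β to C4 of the 2,4-disubstituted furan ring. The key step is a copper-catalysed coupling of a primary alkyl Grignard reagent with a (Z)-2-methylalk-2-enyl bromide. It exploits the allylic activation of C8 by C6=C7 and joins both halves in one operation, keeping the preset Z geometry and the C3 centre (from (R)-citronellic acid). Its precursors are the bis-furan bromide 10 and the ester-bearing allylic bromide 17.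

Key step: step 10

Remark: 3-(bromomethyl)furan (2), (R)-citronellic acid (11) and the Still–Gennari phosphonate are taken as purchased; 2 is used fresh because furfuryl-type halides are labile.

Step 1
Reactants: 1 furan-3-carbaldehyde; 2 3-(bromomethyl)furan
Product: 6 5-(furan-3-ylmethyl)furan-3-carbaldehyde, via lithium amino alkoxide 3 (not isolated), via 5-lithiofuran 4 (not isolated), via alkylated amino alkoxide 5 (not isolated)
Conditions: morpholine, n-BuLi, THF, −78 °C; then 1; s-BuLi, −78 °C; then 2, −78 °C → rt; H2O
Reagents that add atoms: none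
Why: In situ protection of the aldehyde as its bulky lithium morpholino alkoxide blocks carbonyl addition and should steer s-BuLi deprotonation to the unhindered α-position C5, so that alkylation by the furfuryl-type bromide and collapse of the hemiaminal on aqueous work-up give the 2,4-disubstituted furan (α-amino alkoxide directed lithiation–alkylation).

Step 2
Reactants: 6 5-(furan-3-ylmethyl)furan-3-carbaldehyde
Product: 7 4-ethenyl-2-(furan-3-ylmethyl)furan
Conditions: Ph3PCH3Br, KOtBu, THF, 0 °C → rt
Reagents that add atoms: methyltriphenylphosphonium bromide, C[P+](c1ccccc1)(c1ccccc1)c1ccccc1.[Br-]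
Why: Wittig methylenation with the non-stabilised ylide converts the aldehyde into the terminal alkene under conditions to which both furan rings should be inert.

Step 3
Reactants: 7 4-ethenyl-2-(furan-3-ylmethyl)furan
Product: 9 2-[5-(furan-3-ylmethyl)furan-3-yl]ethan-1-ol, via B-alkyl-9-BBN 8 (not isolated)
Conditions: 9-BBN, THF, 0 °C → rt; then NaOH, H2O2, 0 °C
Reagents that add atoms: hydrogen peroxide, OO
Why: Hydroboration with the bulky 9-BBN should place boron on the terminal vinyl carbon and spare the furan rings, and alkaline peroxide oxidation then gives the primary alcohol (anti-Markovnikov hydroboration–oxidation).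

Step 4
Reactants: 9 2-[5-(furan-3-ylmethyl)furan-3-yl]ethan-1-ol
Product: 10 4-(2-bromoethyl)-2-(furan-3-ylmethyl)furan
Conditions: CBr4, PPh3, CH2Cl2, 0 °C
Reagents that add atoms: carbon tetrabromide, BrC(Br)(Br)Br
Why: Appel reaction, in which the alkoxyphosphonium ion of the primary alcohol is displaced by bromide under neutral conditions that the acid-sensitive furans should tolerate.

Step 5
Reactants: 11 (R)-citronellic acid
Product: 13 (3R)-3-methyl-6-oxohexanoic acid, via secondary ozonide 12 (not isolated)
Conditions: O3, CH2Cl2, −78 °C; then PPh3, −78 °C → rt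
Reagents that add atoms: ozone, [O-][O+]=O
Why: Ozonolysis of the trisubstituted alkene (Criegee mechanism) with reductive cleavage of the ozonide should deliver the C6 aldehyde, the C3 stereocentre being taken unchanged from (R)-citronellic acid.

Step 6
Reactants: 13 (3R)-3-methyl-6-oxohexanoic acid
Product: 14 (3R,6Z)-8-ethoxy-3,7-dimethyl-8-oxooct-6-enoic acid
Conditions: 13, KHMDS (1.0 equiv), THF, −78 °C; added to (CF3CH2O)2P(O)CH(CH3)CO2Et, KHMDS, 18-crown-6, THF, −78 °C; aq. HCl
Reagents that add atoms: ethyl 2-[bis(2,2,2-trifluoroethoxy)phosphoryl]propanoate, CCOC(=O)C(C)P(=O)(OCC(F)(F)F)OCC(F)(F)F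
Why: Still–Gennari variant of the Horner–Wadsworth–Emmons reaction, in which the electron-poor phosphonate under dissociating conditions should eliminate from the kinetic adduct and so give the (Z)-α-methyl enoate, while the acid rides through as its potassium carboxylate.

Step 7
Reactants: 14 (3R,6Z)-8-ethoxy-3,7-dimethyl-8-oxooct-6-enoic acid
Product: 15 (3R,6Z)-8-hydroxy-3,7-dimethyloct-6-enoic acid
Conditions: DIBAL-H (3.5 equiv), CH2Cl2, −78 → −40 °C; aq. Rochelle salt, then aq. citric acid
Reagents that add atoms: none
Why: DIBAL-H should first turn the acid into an aluminium carboxylate that resists hydride at low temperature and then reduce the conjugated ethyl ester in the 1,2 sense to the allylic alcohol, leaving the Z alkene and C3 untouched (chemoselective ester reduction).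

Step 8
Reactants: 15 (3R,6Z)-8-hydroxy-3,7-dimethyloct-6-enoic acid
Product: 16 methyl (3R,6Z)-8-hydroxy-3,7-dimethyloct-6-enoate
Conditions: MeI, K2CO3, DMF, 0 °C → rt
Reagents that add atoms: iodomethane, CI
Why: SN2 O-methylation of the potassium carboxylate, which is far more nucleophilic than the neutral allylic hydroxyl under carbonate conditions, should give the methyl ester selectively.

Step 9
Reactants: 16 methyl (3R,6Z)-8-hydroxy-3,7-dimethyloct-6-enoate
Product: 17 methyl (3R,6Z)-8-bromo-3,7-dimethyloct-6-enoate
Conditions: CBr4, PPh3, CH2Cl2, −20 → 0 °C; used at once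
Reagents that add atoms: carbon tetrabromide, BrC(Br)(Br)Br
Why: Appel bromination proceeds by direct SN2 displacement at the primary allylic carbon, so neither allylic transposition nor Z/E isomerisation is expected at low temperature.

Step 10
Reactants: 10 4-(2-bromoethyl)-2-(furan-3-ylmethyl)furan; 17 methyl (3R,6Z)-8-bromo-3,7-dimethyloct-6-enoate
Product: 19 methyl (3R,6Z)-10-[5-(furan-3-ylmethyl)furan-3-yl]-3,7-dimethyldec-6-enoate, via Grignard reagent 18 (not isolated)
Conditions: 10, Mg, THF, rt; then added to 17, Li2CuCl4 (5 mol %), THF, −78 → −30 °C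
Reagents that add atoms: none
Why: The Grignard reagent 18 transmetalates to an alkylcuprate, which should undergo SN2-type oxidative addition at the primary allylic carbon C8 of 17 and fast reductive elimination from the σ-allylcopper(III) species, forming the C8–C9 bond. The closest known reaction type is the copper-catalysed cross-coupling of alkyl Grignard reagents with allylic halides (Li2CuCl4 catalysis), the classical head-to-tail coupling of 2-methylalk-2-enyl halides in terpenoid synthesis. No ring is closed and no stereocentre is formed; C3 is remote and is not touched. The step needs attack at C8 (α) and not at C6 (γ), retention of the 6Z geometry, and reaction at C–Br in preference to the methyl ester. These should be secured by the unhindered primary C8 terminus against the secondary C6, by the Li2CuCl4/THF/−78 °C regime in which reductive elimination outruns σ–π–σ equilibration, and by the much higher reactivity of an allylic bromide towards the cuprate than of an ester towards RMgBr at this temperature.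

Compound list
1 | furan-3-carbaldehyde | O=Cc1ccoc1 | starting material
2 | 3-(bromomethyl)furan | BrCc1ccoc1 | starting material
3 | lithium (furan-3-yl)(morpholin-4-yl)methanolate | [Li]OC(c1ccoc1)N1CCOCC1 | intermediate
4 | lithium (5-lithiofuran-3-yl)(morpholin-4-yl)methanolate | [Li]OC(c1coc([Li])c1)N1CCOCC1 | intermediate
5 | lithium [5-(furan-3-ylmethyl)furan-3-yl](morpholin-4-yl)methanolate | [Li]OC(c1coc(Cc2ccoc2)c1)N1CCOCC1 | intermediate
6 | 5-(furan-3-ylmethyl)furan-3-carbaldehyde | O=Cc1coc(Cc2ccoc2)c1 | intermediate
7 | 4-ethenyl-2-(furan-3-ylmethyl)furan | C=Cc1coc(Cc2ccoc2)c1 | intermediate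
8 | 9-{2-[5-(furan-3-ylmethyl)furan-3-yl]ethyl}-9-borabicyclo[3.3.1]nonane | c1c(Cc2ccoc2)occ1CCB1C2CCCC1CCC2 | intermediate
9 | 2-[5-(furan-3-ylmethyl)furan-3-yl]ethan-1-ol | OCCc1coc(Cc2ccoc2)c1 | intermediate
10 | 4-(2-bromoethyl)-2-(furan-3-ylmethyl)furan | BrCCc1coc(Cc2ccoc2)c1 | intermediate
11 | (R)-citronellic acid, (3R)-3,7-dimethyloct-6-enoic acid | OC(=O)C[C@H](C)CCC=C(C)C | starting material
12 | (3R)-5-(5,5-dimethyl-1,2,4-trioxolan-3-yl)-3-methylpentanoic acid (epimers at the ring carbon) | OC(=O)C[C@H](C)CCC1OOC(C)(C)O1 | intermediate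
13 | (3R)-3-methyl-6-oxohexanoic acid | OC(=O)C[C@H](C)CCC=O | intermediate
14 | (3R,6Z)-8-ethoxy-3,7-dimethyl-8-oxooct-6-enoic acid | OC(=O)C[C@H](C)CC/C=C(/C)C(=O)OCC | intermediate
15 | (3R,6Z)-8-hydroxy-3,7-dimethyloct-6-enoic acid | OC(=O)C[C@H](C)CC/C=C(/C)CO | intermediate
16 | methyl (3R,6Z)-8-hydroxy-3,7-dimethyloct-6-enoate | COC(=O)C[C@H](C)CC/C=C(/C)CO | intermediate
17 | methyl (3R,6Z)-8-bromo-3,7-dimethyloct-6-enoate | COC(=O)C[C@H](C)CC/C=C(/C)CBr | intermediate
18 | {2-[5-(furan-3-ylmethyl)furan-3-yl]ethyl}magnesium bromide | Br[Mg]CCc1coc(Cc2ccoc2)c1 | intermediate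
19 | methyl (3R,6Z)-10-[5-(furan-3-ylmethyl)furan-3-yl]-3,7-dimethyldec-6-enoate | COC(=O)C[C@H](C)CC/C=C(/C)CCCc1coc(Cc2ccoc2)c1 | target

Total step count: 10.
Longest linear sequence: 6 steps (steps 5–10 from 11); the furan branch is 5 steps (steps 1–4 and 10).

Steps most likely to fail

Step 10. The coupling may suffer from γ-attack at C6, from loss of the Z geometry by equilibration of the allylcopper intermediate, from addition of the Grignard reagent to the methyl ester, or from homocoupling. The fallback makes the same bond by sulfone alkylation; it sets out from 10 and 17 and comes back at 19. Compound 10 and sodium benzenesulfinate (DMF, 60 °C) should give 4-[2-(benzenesulfonyl)ethyl]-2-(furan-3-ylmethyl)furan F1. Its α-sulfonyl carbanion (n-BuLi, THF, −78 °C) would be alkylated by 17 in an SN2 reaction to methyl (3R,6Z)-9-(benzenesulfonyl)-10-[5-(furan-3-ylmethyl)furan-3-yl]-3,7-dimethyldec-6-enoate F2 (C9 epimers). Reductive desulfonylation (Na(Hg), Na2HPO4, MeOH, −20 °C) would then give 19.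

Step 1. Halogen–metal exchange or proton transfer between the 5-lithio species 4 and the labile bromide 2, or lithiation at C2 in place of C5, may erode the alkylation. The fallback forms the same bond by cross-coupling; it sets out from 1 and 2 and comes back at 6. Electrophilic bromination of 1 (Br2, AlCl3, CH2Cl2, 0 °C → rt) should go to the α-position C5, remote from the formyl group, and give 5-bromofuran-3-carbaldehyde F3. Zinc insertion into 2 (Zn, LiCl, THF, 0 °C) would give (furan-3-ylmethyl)zinc bromide F4. Negishi coupling of F3 with F4 (Pd(PPh3)4, THF, rt) should give 6.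

Step 7. DIBAL-H may over-reduce the aluminium carboxylate, or the Z-enoate may suffer conjugate reduction or isomerisation. The fallback brings in the allylic oxygen without any ester reduction; it sets out from 13 and comes back at 16. Esterification (TMSCHN2, MeOH–toluene, 0 °C) would give methyl (3R)-3-methyl-6-oxohexanoate F5. Stork–Zhao-type olefination with (1-iodoethylidene)triphenylphosphorane (from ethyltriphenylphosphonium iodide, n-BuLi, I2, then NaHMDS, THF, −78 °C) should give methyl (3R,6Z)-7-iodo-3-methyloct-6-enoate F6. Stille coupling with (tributylstannyl)methanol (Pd(PPh3)4, dioxane, 80 °C) would replace iodine by CH2OH with retention of the alkene geometry and give 16.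

Further compounds
F1 | step 10 | 4-[2-(benzenesulfonyl)ethyl]-2-(furan-3-ylmethyl)furan | O=S(=O)(CCc1coc(Cc2ccoc2)c1)c1ccccc1
F2 | step 10 | methyl (3R,6Z)-9-(benzenesulfonyl)-10-[5-(furan-3-ylmethyl)furan-3-yl]-3,7-dimethyldec-6-enoate (C9 epimers) | COC(=O)C[C@H](C)CC/C=C(/C)CC(Cc1coc(Cc2ccoc2)c1)S(=O)(=O)c1ccccc1
F3 | step 1 | 5-bromofuran-3-carbaldehyde | O=Cc1coc(Br)c1
F4 | step 1 | (furan-3-ylmethyl)zinc bromide | Br[Zn]Cc1ccoc1
F5 | step 7 | methyl (3R)-3-methyl-6-oxohexanoate | COC(=O)C[C@H](C)CCC=O
F6 | step 7 | methyl (3R,6Z)-7-iodo-3-methyloct-6-enoate | COC(=O)C[C@H](C)CC/C=C(/C)I
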